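**Plan**

- Retrosynthesis: the aryl ketone is taken back to a silyl-protected benzylic alcohol and the C2=C3 enone to the saturated ketone. The ring is then opened at C4–C5 while the side chain is moved back from C6 to C1 (retro Prins–pinacol), which gives an acyclic tertiary allylic silyl ether carrying a dimethyl acetal.
- Enabling feature: in the cyclohexenone ring, the methoxy-bearing C4 is joined through the C5 methylene to the quaternary C6, which sits next to the C1 carbonyl. C4 can therefore start as an acetal (oxocarbenium) carbon that already carries OMe, C5 as the CH2 end of a 1,1-disubstituted alkene, and C1 as a silyloxy carbinol that hands its side chain to C6.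
- The acyclic precursor is cut at C1–CH2 (organocerium addition to an enone), at C1–C6 (dienyl Grignard reagent plus Weinreb amide) and inside the side chain (Evans aldol).
- Forward: aldol, Weinreb amide, enone, tertiary carbinol, then the single ring-forming step (Prins–pinacol), Saegusa dehydrogenation, desilylation, oxidation.
- Stereochemistry: the methyl-bearing centre comes from the Evans syn-aldol with the (R)-auxiliary; the carbinol centre from Felkin–Anh addition; C6 and C4 from chirality transfer in the key step (chair closure, suprafacial 1,2-shift). The benzylic centre is only a relay and ends as the ketone.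

Key step: step 8

Remark: the benzylic oxygen is kept as a silyl ether until the last step because the group that migrates in step 8 must be an alkyl carbon and not an α-acyl carbon; 2-bromopenta-1,4-diene is made (step 4) and not assumed to be purchasable.

**Route**

Step 1
Reactants: 1 (4R)-4-benzyl-3-propanoyl-1,3-oxazolidin-2-one; 2 3,4-dimethoxybenzaldehyde
Product: 4 (4R)-4-benzyl-3-[(2R,3R)-3-(3,4-dimethoxyphenyl)-3-hydroxy-2-methylpropanoyl]-1,3-oxazolidin-2-one, via boron enolate 3 (not isolated)
Conditions: Bu2BOTf, i-Pr2NEt, CH2Cl2, 0 °C; 2, −78 → 0 °C; then pH 7 buffer, MeOH, H2O2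
Reagents that add atoms: none
Why: Evans boron syn-aldol reaction, in which the (Z)-enolate 3 reacts through a chair Zimmerman–Traxler transition state on the face away from the benzyl group of the (R)-auxiliary and should set both new centres as (2R,3R).

Step 2
Reactants: 4
Product: 5 (2R,3R)-3-(3,4-dimethoxyphenyl)-3-hydroxy-N-methoxy-N,2-dimethylpropanamide
Conditions: MeNHOMe·HCl, AlMe3, CH2Cl2, 0 °C → rt
Reagents that add atoms: N,O-dimethylhydroxylamine hydrochloride, CNOC.Cl
Why: aluminium amide transamination of the N-acyl oxazolidinone (Weinreb amide formation), helped by the free β-hydroxyl group, should release the auxiliary without touching either stereocentre.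

Step 3
Reactants: 5
Product: 6 (2R,3R)-3-[(tert-butyldimethylsilyl)oxy]-3-(3,4-dimethoxyphenyl)-N-methoxy-N,2-dimethylpropanamide
Conditions: TBSCl, imidazole, DMF, rt
Reagents that add atoms: tert-butyldimethylsilyl chloride, CC(C)(C)[Si](C)(C)Cl
Why: standard silylation of a secondary benzylic alcohol; the bulky, non-chelating silyl ether is what the Felkin–Anh addition in step 6 requires.

Step 4
Reactants: 7 2,3-dibromoprop-1-ene; 8 vinylmagnesium bromide
Product: 9 2-bromopenta-1,4-diene
Conditions: Li2CuCl4 (3 mol %), THF, −20 → 0 °C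
Reagents that add atoms: none
Why: copper-catalysed coupling of a vinyl Grignard reagent with an allylic bromide; SN2 and SN2' attack lead to the same product and the vinylic C–Br bond should stay intact.

Step 5
Reactants: 9 2-bromopenta-1,4-diene; 6 silyl-protected Weinreb amide
Product: 11 (1R,2R)-1-[(tert-butyldimethylsilyl)oxy]-1-(3,4-dimethoxyphenyl)-2-methyl-4-methylidenehept-6-en-3-one, via dienyl Grignard reagent 10 (not isolated)
Conditions: Mg, THF, rt (9 → 10); then 6, THF, −20 → 0 °C; cold 1 M HCl
Reagents that add atoms: none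
Why: Weinreb ketone synthesis, in which the chelated tetrahedral adduct of 10 collapses to the enone only on acidic quench, so over-addition and enolisation of the α-stereocentre should be avoided and the released amine is protonated before it can add to the enone.

Step 6
Reactants: 12 3-bromo-1,1-dimethoxypropane; 11 enone
Product: 14 (1R,2R,3R)-1-[(tert-butyldimethylsilyl)oxy]-1-(3,4-dimethoxyphenyl)-3-(3,3-dimethoxypropyl)-2-methyl-4-methylidenehept-6-en-3-ol, via acetal Grignard reagent 13 (not isolated)
Conditions: Mg, THF, rt (12 → 13); CeCl3, THF, −78 °C; then 11, −78 °C; H2O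
Reagents that add atoms: none
Why: organocerium 1,2-addition to an enolisable enone suppresses conjugate addition and deprotonation, and Felkin–Anh control (attack anti to the CH(OTBS)Ar group, past the α-hydrogen) should give the (3R)-carbinol.

Step 7
Reactants: 14
Product: 15 3-O-trimethylsilyl ether of 14, (1R,2R,3R)-1-[(tert-butyldimethylsilyl)oxy]-1-(3,4-dimethoxyphenyl)-3-(3,3-dimethoxypropyl)-2-methyl-4-methylidene-3-[(trimethylsilyl)oxy]hept-6-ene
Conditions: N-(trimethylsilyl)imidazole, CH2Cl2, rt
Reagents that add atoms: N-(trimethylsilyl)imidazole, C[Si](C)(C)n1ccnc1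
Why: neutral silyl transfer to the hindered tertiary alcohol leaves the acetal untouched and installs the silyl ether that ends the cationic cascade of step 8 as a ketone.

Step 8
Reactants: 15
Product: 18 (2R,4S)-2-[(1R,2S)-1-[(tert-butyldimethylsilyl)oxy]-1-(3,4-dimethoxyphenyl)propan-2-yl]-4-methoxy-2-(prop-2-en-1-yl)cyclohexan-1-one, via oxocarbenium ion 16 (not isolated), via cyclohexyl cation 17 (not isolated)
Conditions: TMSOTf (0.2 equiv), 2,6-di-tert-butyl-4-methylpyridine (0.3 equiv), CH2Cl2, −78 °C; then aq. NaHCO3
Reagents that add atoms: none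
Why: TMSOTf ionises the dimethyl acetal of 15 to the O-methyl oxocarbenium ion 16, the CH2 terminus of the 1,1-disubstituted alkene attacks its carbon, and the tertiary β-silyloxy cation 17 collapses by a 1,2-shift of the secondary alkyl group from the carbinol carbon, which becomes the ring carbonyl as the silyl group is passed on as TMSOMe. The closest known reaction type is the pinacol-terminated Prins cyclisation (Prins–pinacol) of alkenyl silyl ethers that carry a tethered acetal. The six-membered ring closes at the new C3–C4 bond of 18 in the 6-endo-trig mode with respect to the alkene (exo with respect to the C=O+ bond), through a chair. At C4 the O-methyl oxocarbenium unit points away from the forming ring, so OMe ends equatorial; at C2, allylic 1,2-strain with the allyl group on the cationic carbon forces the bulky CH(CH3)CH(OTBS)Ar group of the carbinol axial, parallel to the empty p orbital, so it migrates suprafacially with retention at the migrating carbon to the face cis to OMe, which transfers the (3R) configuration of the carbinol to both ring centres. The step needs carbon–carbon closure to win over capture of 16 by the silyl ether oxygen, side-chain migration to win over ring contraction by shift of the ring CH2, and the acetal to ionise before the benzylic silyl ether; the reversibility of oxygen capture while silicon stays on oxygen, the axial alignment and higher migratory aptitude of the secondary carbon, and catalytic buffered acid at −78 °C should secure these.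

Step 9
Reactants: 18
Product: 20 (4R,6R)-6-[(1R,2S)-1-[(tert-butyldimethylsilyl)oxy]-1-(3,4-dimethoxyphenyl)propan-2-yl]-4-methoxy-6-(prop-2-en-1-yl)cyclohex-2-en-1-one, via silyl enol ether 19 (not isolated)
Conditions: LiN(SiMe3)2, TMSCl, THF, −78 °C; then Pd(OAc)2, MeCN, rt
Reagents that add atoms: none
Why: Saegusa–Ito dehydrogenation; C6 of 18 is the only enolisable position of the ring ketone, so the kinetic silyl enol ether 19 forms there and palladium diacetate should convert it into the enone without touching a stereocentre.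

Step 10
Reactants: 20
Product: 21 (4R,6R)-6-[(1R,2S)-1-(3,4-dimethoxyphenyl)-1-hydroxypropan-2-yl]-4-methoxy-6-(prop-2-en-1-yl)cyclohex-2-en-1-one
Conditions: HF·pyridine, pyridine, THF, 0 °C → rt
Reagents that add atoms: none
Why: buffered fluoride cleavage of the benzylic silyl ether, to which the allylic methyl ether, the enone and the terminal alkene should be inert.

Step 11
Reactants: 21
Product: 22 (4R,6R)-6-[(2S)-1-(3,4-dimethoxyphenyl)-1-oxopropan-2-yl]-4-methoxy-6-(prop-2-en-1-yl)cyclohex-2-en-1-one (target)
Conditions: Dess–Martin periodinane, CH2Cl2, rt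
Reagents that add atoms: none
Why: Dess–Martin oxidation of the secondary benzylic alcohol under near-neutral conditions should give the aryl ketone without epimerising the adjacent α-centre, which is shielded by the quaternary carbon.

**Compound list**

1 | (4R)-4-benzyl-3-propanoyl-1,3-oxazolidin-2-one | CCC(=O)N1[C@H](Cc2ccccc2)COC1=O | starting material
2 | 3,4-dimethoxybenzaldehyde | COc1ccc(C=O)cc1OC | starting material
3 | dibutylboron (Z)-enolate of 1 | C/C=C(\OB(CCCC)CCCC)N1[C@H](Cc2ccccc2)COC1=O | intermediate
4 | (4R)-4-benzyl-3-[(2R,3R)-3-(3,4-dimethoxyphenyl)-3-hydroxy-2-methylpropanoyl]-1,3-oxazolidin-2-one | O=C(N1[C@H](Cc2ccccc2)COC1=O)[C@H](C)[C@@H](O)c1ccc(OC)c(OC)c1 | intermediate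
5 | (2R,3R)-3-(3,4-dimethoxyphenyl)-3-hydroxy-N-methoxy-N,2-dimethylpropanamide | CON(C)C(=O)[C@H](C)[C@@H](O)c1ccc(OC)c(OC)c1 | intermediate
6 | (2R,3R)-3-[(tert-butyldimethylsilyl)oxy]-3-(3,4-dimethoxyphenyl)-N-methoxy-N,2-dimethylpropanamide | CON(C)C(=O)[C@H](C)[C@@H](O[Si](C)(C)C(C)(C)C)c1ccc(OC)c(OC)c1 | intermediate
7 | 2,3-dibromoprop-1-ene | C=C(Br)CBr | starting material
8 | vinylmagnesium bromide | C=C[Mg]Br | starting material
9 | 2-bromopenta-1,4-diene | C=CCC(Br)=C | intermediate
10 | penta-1,4-dien-2-ylmagnesium bromide | C=CCC(=C)[Mg]Br | intermediate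
11 | (1R,2R)-1-[(tert-butyldimethylsilyl)oxy]-1-(3,4-dimethoxyphenyl)-2-methyl-4-methylidenehept-6-en-3-one | C=CCC(=C)C(=O)[C@H](C)[C@@H](O[Si](C)(C)C(C)(C)C)c1ccc(OC)c(OC)c1 | intermediate
12 | 3-bromo-1,1-dimethoxypropane | COC(CCBr)OC | starting material
13 | 3,3-dimethoxypropylmagnesium bromide | COC(CC[Mg]Br)OC | intermediate
14 | (1R,2R,3R)-1-[(tert-butyldimethylsilyl)oxy]-1-(3,4-dimethoxyphenyl)-3-(3,3-dimethoxypropyl)-2-methyl-4-methylidenehept-6-en-3-ol | C=CCC(=C)[C@@](O)(CCC(OC)OC)[C@H](C)[C@@H](O[Si](C)(C)C(C)(C)C)c1ccc(OC)c(OC)c1 | intermediate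
15 | 3-O-trimethylsilyl ether of 14 | C=CCC(=C)[C@@](O[Si](C)(C)C)(CCC(OC)OC)[C@H](C)[C@@H](O[Si](C)(C)C(C)(C)C)c1ccc(OC)c(OC)c1 | intermediate
16 | O-methyl oxocarbenium ion formed from 15 | C=CCC(=C)[C@@](O[Si](C)(C)C)(CCC=[O+]C)[C@H](C)[C@@H](O[Si](C)(C)C(C)(C)C)c1ccc(OC)c(OC)c1 | intermediate
17 | 5-methoxy-2-(trimethylsilyloxy)-1-(prop-2-en-1-yl)cyclohexyl cation carrying the side chain on C2 | C=CC[C+]1C[C@@H](OC)CC[C@@]1(O[Si](C)(C)C)[C@H](C)[C@@H](O[Si](C)(C)C(C)(C)C)c1ccc(OC)c(OC)c1 | intermediate
18 | (2R,4S)-2-[(1R,2S)-1-[(tert-butyldimethylsilyl)oxy]-1-(3,4-dimethoxyphenyl)propan-2-yl]-4-methoxy-2-(prop-2-en-1-yl)cyclohexan-1-one | C=CC[C@]1([C@H](C)[C@@H](O[Si](C)(C)C(C)(C)C)c2ccc(OC)c(OC)c2)C[C@@H](OC)CCC1=O | intermediate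
19 | trimethylsilyl enol ether of 18 (C1=C6) | C=CC[C@]1([C@H](C)[C@@H](O[Si](C)(C)C(C)(C)C)c2ccc(OC)c(OC)c2)C[C@@H](OC)CC=C1O[Si](C)(C)C | intermediate
20 | (4R,6R)-6-[(1R,2S)-1-[(tert-butyldimethylsilyl)oxy]-1-(3,4-dimethoxyphenyl)propan-2-yl]-4-methoxy-6-(prop-2-en-1-yl)cyclohex-2-en-1-one | C=CC[C@]1([C@H](C)[C@@H](O[Si](C)(C)C(C)(C)C)c2ccc(OC)c(OC)c2)C[C@@H](OC)C=CC1=O | intermediate
21 | (4R,6R)-6-[(1R,2S)-1-(3,4-dimethoxyphenyl)-1-hydroxypropan-2-yl]-4-methoxy-6-(prop-2-en-1-yl)cyclohex-2-en-1-one | C=CC[C@]1([C@H](C)[C@@H](O)c2ccc(OC)c(OC)c2)C[C@@H](OC)C=CC1=O | intermediate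
22 | (4R,6R)-6-[(2S)-1-(3,4-dimethoxyphenyl)-1-oxopropan-2-yl]-4-methoxy-6-(prop-2-en-1-yl)cyclohex-2-en-1-one | C=CC[C@]1([C@H](C)C(=O)c2ccc(OC)c(OC)c2)C[C@@H](OC)C=CC1=O | target

**Count**

Total step count: 11. Longest linear sequence: 10 steps (steps 1–3 and 5–11); step 4 is a one-step side branch.

**Steps most likely to fail**

Step 8. The cationic cascade may leave the intended path in three ways: the silyl ether oxygen may capture the oxocarbenium ion for good, the ring CH2 may shift instead of the side chain (ring contraction), or the benzylic silyl ether may ionise and the side chain be lost by fragmentation.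

Step 6. Facial selectivity in the addition next to the stereocentre may be poor, or the reagent may add in conjugate fashion to the enone. The fallback sets out from 5 and returns at 14; it reverses the order of the two additions and replaces Felkin–Anh control by chelation control. An excess of Grignard reagent 13 should convert 5 into β-hydroxy ketone F1. Grignard reagent 10 (CH2Cl2–THF, −78 °C) should add to the magnesium chelate of F1 on the face away from the α-methyl group and give diol F2 with the same (3R) carbinol. TBSCl and imidazole should silylate only the secondary benzylic hydroxyl and give 14.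

Step 5. The dienyl Grignard reagent may form sluggishly or lose its skipped-diene integrity, and the amine released at the quench may add to the enone. The fallback sets out from 6 and returns at 11; it builds the methylidene group after the ketone. But-3-enylmagnesium bromide should convert 6 into ketone F3. LiN(i-Pr)2 at −78 °C (kinetic enolate at the CH2 group) followed by dimethyl(methylidene)ammonium iodide should give Mannich base F4. MeI should quaternise it to ammonium salt F5, and aqueous NaHCO3 should eliminate trimethylamine to give 11.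

**Further compounds**

F1 | step 6 | (1R,2R)-1-(3,4-dimethoxyphenyl)-1-hydroxy-6,6-dimethoxy-2-methylhexan-3-one | COC(OC)CCC(=O)[C@H](C)[C@@H](O)c1ccc(OC)c(OC)c1
F2 | step 6 | (1R,2R,3R)-1-(3,4-dimethoxyphenyl)-3-(3,3-dimethoxypropyl)-2-methyl-4-methylidenehept-6-ene-1,3-diol | C=CCC(=C)[C@@](O)(CCC(OC)OC)[C@H](C)[C@@H](O)c1ccc(OC)c(OC)c1
F3 | step 5 | (1R,2R)-1-[(tert-butyldimethylsilyl)oxy]-1-(3,4-dimethoxyphenyl)-2-methylhept-6-en-3-one | C=CCCC(=O)[C@H](C)[C@@H](O[Si](C)(C)C(C)(C)C)c1ccc(OC)c(OC)c1
F4 | step 5 | (1R,2R)-1-[(tert-butyldimethylsilyl)oxy]-1-(3,4-dimethoxyphenyl)-4-[(dimethylamino)methyl]-2-methylhept-6-en-3-one (both epimers at C4) | C=CCC(CN(C)C)C(=O)[C@H](C)[C@@H](O[Si](C)(C)C(C)(C)C)c1ccc(OC)c(OC)c1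
F5 | step 5 | N,N,N-trimethylammonium iodide of F4 | C=CCC(C[N+](C)(C)C)C(=O)[C@H](C)[C@@H](O[Si](C)(C)C(C)(C)C)c1ccc(OC)c(OC)c1.[I-]
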